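**Retrosynthetic overview**
1. Target 25 is a depside. The last two steps only unmask ring B of 23: the two MOM ethers first, then the benzyl ester.
2. Key disconnection: ring A of 23 (C1 bearing the ester carbonyl, C2–OMe, C3–H, C4–OMe, C5–H, C6–propyl) is cut at C3–C4 and C5–C6. This gives the 5-carboxy-4-methoxy-6-propyl-2-pyrone 19 (pyrone C5, C4, C3, C6 become arene C1, C2, C3, C6) and 1,1-dimethoxyethene 20 (arene C4 and C5). Pyrone O1–C2 leaves as CO2.
3. Pyrone 19 is assembled on the phenol oxygen of ring B: butanoylketene capture by phenol 10, malonyl C-acylation and lactonisation, then O-methylation.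
4. Phenol 10 comes from 5-propylresorcinol 1 by two directed ortho-metalations: C–O between the MOM ethers, then C–CO2Bn next to the propyl group.
5. Ring order: ring B is the purchased arene, the 2-pyrone ring is made second, and ring A is formed last from the pyrone.

Key step: step 10

Remark: the target is achiral. The only stereogenic species on the route, bridged lactone 21, is a transient racemate (one enantiomer drawn). Tricarbonyl 17 is an enolised, configurationally labile tautomer mixture drawn in its keto form without a descriptor.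

**Route**

Step 1
Reactants: 1 5-propylresorcinol
Product: 2 1,3-bis(methoxymethoxy)-5-propylbenzene
Conditions: MOMCl, i-Pr2NEt, CH2Cl2, 0 °C to rt
Reagents that add atoms: chloromethyl methyl ether, COCCl
Why: O-alkylation of both phenols by the reactive α-chloro ether under amine base (Williamson-type etherification) should give the bis-acetal, whose OMOM groups later direct both metalations.

Step 2
Reactants: 2 1,3-bis(methoxymethoxy)-5-propylbenzene
Product: 5 2,6-bis(methoxymethoxy)-4-propylphenol, via aryllithium 3 (not isolated), via lithium aryltrimethoxyborate 4 (not isolated)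
Conditions: n-BuLi, THF, 0 °C; B(OMe)3, −78 °C to rt; 30% aq. H2O2, 0 °C to rt
Reagents that add atoms: hydrogen peroxide, OO
Why: Directed ortho-metalation removes the most acidic ring proton, the one flanked and chelated by both OMOM groups, and borylation followed by peroxide-induced 1,2-aryl shift from boron to oxygen (boronate oxidation) should give the phenol.

Step 3
Reactants: 5 2,6-bis(methoxymethoxy)-4-propylphenol
Product: 6 tert-butyl[2,6-bis(methoxymethoxy)-4-propylphenoxy]dimethylsilane
Conditions: TBSCl, imidazole, DMF, rt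
Reagents that add atoms: tert-butyldimethylsilyl chloride, CC(C)(C)[Si](C)(C)Cl
Why: Imidazole-promoted silylation of the phenol gives an ether that tolerates alkyllithium at low temperature and is cleaved by fluoride without touching MOM ethers or a benzyl ester.

Step 4
Reactants: 6 tert-butyl[2,6-bis(methoxymethoxy)-4-propylphenoxy]dimethylsilane
Product: 9 benzyl 3-(tert-butyldimethylsilyloxy)-2,4-bis(methoxymethoxy)-6-propylbenzoate, via aryllithium 7 (not isolated), via lithium benzoate 8 (not isolated)
Conditions: s-BuLi, TMEDA, THF, −78 °C; CO2 (gas), −78 °C to rt; then BnBr, DMF, 40 °C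
Reagents that add atoms: carbon dioxide, O=C=O; benzyl bromide, BrCc1ccccc1
Why: With the site between the oxygens blocked, directed ortho-metalation by an OMOM group can only occur at the two symmetry-equivalent ring positions next to the propyl group, and carboxylation followed by SN2 O-benzylation of the lithium carboxylate should give the ester.

Step 5
Reactants: 9 benzyl 3-(tert-butyldimethylsilyloxy)-2,4-bis(methoxymethoxy)-6-propylbenzoate
Product: 10 benzyl 3-hydroxy-2,4-bis(methoxymethoxy)-6-propylbenzoate
Conditions: Bu4NF, AcOH, THF, 0 °C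
Reagents that add atoms: none
Why: Fluoride-mediated desilylation cleaves the aryl silyl ether, and the acetic acid buffer keeps the phenoxide from attacking the benzyl ester while the MOM ethers are inert.

Step 6
Reactants: 11 2,2-dimethyl-1,3-dioxane-4,6-dione; 12 butanoyl chloride
Product: 13 5-(1-hydroxybutylidene)-2,2-dimethyl-1,3-dioxane-4,6-dione
Conditions: pyridine, CH2Cl2, 0 °C to rt; dilute HCl work-up
Reagents that add atoms: none
Why: C-acylation of the strongly acidic cyclic malonate by the acid chloride under pyridine (Oikawa–Yonemitsu acylation of Meldrum's acid) should give the enolised acyl derivative.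

Step 7
Reactants: 10 benzyl 3-hydroxy-2,4-bis(methoxymethoxy)-6-propylbenzoate; 13 5-(1-hydroxybutylidene)-2,2-dimethyl-1,3-dioxane-4,6-dione
Product: 15 3-benzyloxycarbonyl-2,6-bis(methoxymethoxy)-4-propylphenyl 3-oxohexanoate, via butanoylketene 14 (not isolated)
Conditions: PhMe, 110 °C
Reagents that add atoms: none
Why: Thermal retro-[4+2] fragmentation of the acyl Meldrum's acid releases acetone and CO2 and gives butanoylketene, a small and very electrophilic acylating agent that the doubly ortho-substituted phenol should capture by addition of its O–H, so a crowded esterification is avoided.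

Step 8
Reactants: 15 3-benzyloxycarbonyl-2,6-bis(methoxymethoxy)-4-propylphenyl 3-oxohexanoate; 16 methyl 3-chloro-3-oxopropanoate
Product: 18 3-benzyloxycarbonyl-2,6-bis(methoxymethoxy)-4-propylphenyl 4-hydroxy-2-oxo-6-propyl-2H-pyran-5-carboxylate, via acyclic tricarbonyl diester 17 (not isolated)
Conditions: MgCl2, pyridine, CH2Cl2, 0 °C to rt; then DBU, 4 Å molecular sieves, PhMe, 70 °C
Reagents that add atoms: none
Why: Rathke-type C-acylation of the magnesium-chelated β-keto ester gives the 2-acyl-3-oxoglutarate, whose butanoyl enolate oxygen then attacks the methyl ester (6-exo-trig lactonisation with loss of methanol, which the sieves take up) to give the 4-hydroxy-2-pyrone; the aryl ester cannot lactonise because that would need a four-membered ring.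

Step 9
Reactants: 18 3-benzyloxycarbonyl-2,6-bis(methoxymethoxy)-4-propylphenyl 4-hydroxy-2-oxo-6-propyl-2H-pyran-5-carboxylate
Product: 19 3-benzyloxycarbonyl-2,6-bis(methoxymethoxy)-4-propylphenyl 4-methoxy-2-oxo-6-propyl-2H-pyran-5-carboxylate
Conditions: Me2SO4, K2CO3, acetone, rt to 50 °C
Reagents that add atoms: dimethyl sulfate, COS(=O)(=O)OC
Why: SN2 O-methylation of the acidic vinylogous-acid hydroxyl with dimethyl sulfate under K2CO3 should give the 4-methoxy-2-pyrone and not the 2-methoxy-4-pyrone, as is usual for 6-alkyl-4-hydroxy-2-pyrones, and neither ester is affected.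

Step 10
Reactants: 19 3-benzyloxycarbonyl-2,6-bis(methoxymethoxy)-4-propylphenyl 4-methoxy-2-oxo-6-propyl-2H-pyran-5-carboxylate; 20 1,1-dimethoxyethene
Product: 23 benzyl 3-(2,4-dimethoxy-6-propylbenzoyloxy)-2,4-bis(methoxymethoxy)-6-propylbenzoate, via bridged lactone 21 (not isolated), via cyclohexadiene ketal 22 (not isolated)
Conditions: 1,1-dimethoxyethene (8 equiv), PhMe, sealed tube, 130 °C
Reagents that add atoms: none
Why: The electron-rich CH2 of the ketene acetal adds to pyrone C6, which is the β-carbon of the 5-ester and the vinylogous terminus of the lactone carbonyl, and the developing dimethoxycarbenium carbon is captured by C3, which the 4-methoxy group makes the nucleophilic end of the diene, so bridged lactone 21 forms in a polar, strongly asynchronous [4+2] cycloaddition. The closest known reaction is the inverse-demand Diels–Alder reaction of 2-pyrone-5-carboxylates with ketene acetals, which delivers 4-alkoxybenzoates. Ring A is closed by this intermolecular [4+2] event (bonds C6–CH2 and C3–C(OMe)2), after which retro-[4+2] loss of the O1–C2 bridge as CO2 gives diene ketal 22 and thermal 1,2-elimination of methanol aromatises it. No stereocentre remains, because the two bridgehead centres of racemic 21 are destroyed when CO2 is extruded. The step needs regioselectivity (new methoxy para and not meta to the ester), and this follows from the matched polarisation of the pyrone (C6 electrophilic, C3 nucleophilic) and of the acetal (CH2 nucleophilic, acetal carbon electrophilic). The large excess of acetal is meant to offset the deactivating 4-methoxy and the hindering 6-propyl group and to scavenge the liberated methanol.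

Step 11
Reactants: 23 benzyl 3-(2,4-dimethoxy-6-propylbenzoyloxy)-2,4-bis(methoxymethoxy)-6-propylbenzoate
Product: 24 benzyl 3-(2,4-dimethoxy-6-propylbenzoyloxy)-2,4-dihydroxy-6-propylbenzoate
Conditions: HCl (3 M in MeOH), THF, rt to 40 °C
Reagents that add atoms: none
Why: Acid-catalysed transacetalisation with methanol removes both MOM groups as dimethoxymethane, the two doubly ortho-substituted esters should resist methanolysis, and the carboxyl group is still masked so decarboxylation cannot occur.

Step 12
Reactants: 24 benzyl 3-(2,4-dimethoxy-6-propylbenzoyloxy)-2,4-dihydroxy-6-propylbenzoate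
Product: 25 3-(2,4-dimethoxy-6-propylbenzoyloxy)-2,4-dihydroxy-6-propylbenzoic acid
Conditions: H2 (1 atm), 10% Pd/C, EtOAc, rt
Reagents that add atoms: none
Why: Catalytic hydrogenolysis of the benzylic C–O bond frees the acid under neutral conditions, so the aroyl group should not migrate to the neighbouring phenols (no base) and the salicylic-type acid should not decarboxylate (no heat or strong acid).

**Compound list**
1 | 5-propylresorcinol | CCCc1cc(O)cc(O)c1 | starting material
2 | 1,3-bis(methoxymethoxy)-5-propylbenzene | CCCc1cc(OCOC)cc(OCOC)c1 | intermediate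
3 | [2,6-bis(methoxymethoxy)-4-propylphenyl]lithium | CCCc1cc(OCOC)c([Li])c(OCOC)c1 | intermediate
4 | lithium [2,6-bis(methoxymethoxy)-4-propylphenyl]trimethoxyborate | CCCc1cc(OCOC)c([B-](OC)(OC)OC)c(OCOC)c1.[Li+] | intermediate
5 | 2,6-bis(methoxymethoxy)-4-propylphenol | CCCc1cc(OCOC)c(O)c(OCOC)c1 | intermediate
6 | tert-butyl[2,6-bis(methoxymethoxy)-4-propylphenoxy]dimethylsilane | CCCc1cc(OCOC)c(O[Si](C)(C)C(C)(C)C)c(OCOC)c1 | intermediate
7 | [3-(tert-butyldimethylsilyloxy)-2,4-bis(methoxymethoxy)-6-propylphenyl]lithium | CCCc1cc(OCOC)c(O[Si](C)(C)C(C)(C)C)c(OCOC)c1[Li] | intermediate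
8 | lithium 3-(tert-butyldimethylsilyloxy)-2,4-bis(methoxymethoxy)-6-propylbenzoate | CCCc1cc(OCOC)c(O[Si](C)(C)C(C)(C)C)c(OCOC)c1C(=O)[O-].[Li+] | intermediate
9 | benzyl 3-(tert-butyldimethylsilyloxy)-2,4-bis(methoxymethoxy)-6-propylbenzoate | CCCc1cc(OCOC)c(O[Si](C)(C)C(C)(C)C)c(OCOC)c1C(=O)OCc1ccccc1 | intermediate
10 | benzyl 3-hydroxy-2,4-bis(methoxymethoxy)-6-propylbenzoate | CCCc1cc(OCOC)c(O)c(OCOC)c1C(=O)OCc1ccccc1 | intermediate
11 | 2,2-dimethyl-1,3-dioxane-4,6-dione | CC1(C)OC(=O)CC(=O)O1 | starting material
12 | butanoyl chloride | CCCC(Cl)=O | starting material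
13 | 5-(1-hydroxybutylidene)-2,2-dimethyl-1,3-dioxane-4,6-dione | CCCC(O)=C1C(=O)OC(C)(C)OC1=O | intermediate
14 | butanoylketene (3-oxohex-1-en-1-one) | CCCC(=O)C=C=O | intermediate
15 | 3-benzyloxycarbonyl-2,6-bis(methoxymethoxy)-4-propylphenyl 3-oxohexanoate | CCCC(=O)CC(=O)Oc1c(OCOC)cc(CCC)c(C(=O)OCc2ccccc2)c1OCOC | intermediate
16 | methyl 3-chloro-3-oxopropanoate | COC(=O)CC(Cl)=O | starting material
17 | 1-[3-benzyloxycarbonyl-2,6-bis(methoxymethoxy)-4-propylphenyl] 5-methyl 2-butanoyl-3-oxopentanedioate (keto form of the enol mixture) | CCCC(=O)C(C(=O)CC(=O)OC)C(=O)Oc1c(OCOC)cc(CCC)c(C(=O)OCc2ccccc2)c1OCOC | intermediate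
18 | 3-benzyloxycarbonyl-2,6-bis(methoxymethoxy)-4-propylphenyl 4-hydroxy-2-oxo-6-propyl-2H-pyran-5-carboxylate | CCCc1oc(=O)cc(O)c1C(=O)Oc1c(OCOC)cc(CCC)c(C(=O)OCc2ccccc2)c1OCOC | intermediate
19 | 3-benzyloxycarbonyl-2,6-bis(methoxymethoxy)-4-propylphenyl 4-methoxy-2-oxo-6-propyl-2H-pyran-5-carboxylate | CCCc1oc(=O)cc(OC)c1C(=O)Oc1c(OCOC)cc(CCC)c(C(=O)OCc2ccccc2)c1OCOC | intermediate
20 | 1,1-dimethoxyethene | C=C(OC)OC | starting material
21 | 3-benzyloxycarbonyl-2,6-bis(methoxymethoxy)-4-propylphenyl 5,8,8-trimethoxy-3-oxo-1-propyl-2-oxabicyclo[2.2.2]oct-5-ene-6-carboxylate (racemic, one enantiomer drawn) | CCC[C@@]12OC(=O)[C@@H](C(OC)=C1C(=O)Oc3c(OCOC)cc(CCC)c(C(=O)OCc4ccccc4)c3OCOC)C(OC)(OC)C2 | intermediate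
22 | 3-benzyloxycarbonyl-2,6-bis(methoxymethoxy)-4-propylphenyl 4,4,6-trimethoxy-2-propylcyclohexa-1,5-diene-1-carboxylate | CCCC1=C(C(=O)Oc2c(OCOC)cc(CCC)c(C(=O)OCc3ccccc3)c2OCOC)C(OC)=CC(OC)(OC)C1 | intermediate
23 | benzyl 3-(2,4-dimethoxy-6-propylbenzoyloxy)-2,4-bis(methoxymethoxy)-6-propylbenzoate | CCCc1cc(OC)cc(OC)c1C(=O)Oc1c(OCOC)cc(CCC)c(C(=O)OCc2ccccc2)c1OCOC | intermediate
24 | benzyl 3-(2,4-dimethoxy-6-propylbenzoyloxy)-2,4-dihydroxy-6-propylbenzoate | CCCc1cc(OC)cc(OC)c1C(=O)Oc1c(O)cc(CCC)c(C(=O)OCc2ccccc2)c1O | intermediate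
25 | 3-(2,4-dimethoxy-6-propylbenzoyloxy)-2,4-dihydroxy-6-propylbenzoic acid | CCCc1cc(OC)cc(OC)c1C(=O)Oc1c(O)cc(CCC)c(C(=O)O)c1O | target

**Step count and risk**

Total step count: 12. Longest linear sequence: 11 steps (steps 1–5 and 7–12); step 6 is a one-step branch.

Steps most likely to fail:

1. Step 10. The cycloaddition may stall because the 4-methoxy donor and the 6-propyl group lower the electrophilicity and accessibility of pyrone C6, while the ketene acetal oligomerises at the temperature required. The fallback gives up the pyrone route to ring A and brings ring A in as a finished acid that is esterified with ring B. It sets out from 1 and from phenol 10. Methylation of 1 (Me2SO4, K2CO3, acetone) should give 1,3-dimethoxy-5-propylbenzene F1. Vilsmeier–Haack formylation (POCl3, DMF) next to the propyl group should give 2,4-dimethoxy-6-propylbenzaldehyde F2. Pinnick oxidation (NaClO2, NaH2PO4, 2-methylbut-2-ene) should give 2,4-dimethoxy-6-propylbenzoic acid F3, and oxalyl chloride with catalytic DMF should give 2,4-dimethoxy-6-propylbenzoyl chloride F4. Acylation of 10 with this chloride (Et3N, DMAP, CH2Cl2) comes back to the route at 23.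

2. Step 8. The malonyl chloride may self-condense through its ketene instead of C-acylating, and during the base-mediated lactonisation the aryloxy group may be lost, either by elimination to an acylketene or by exchange with the liberated methanol. The fallback completes the pyrone on a tert-butyl ester, which cannot leave in this way and allows more forcing acylation, and attaches ring B afterwards. It sets out from 13. Heating with tert-butanol in toluene should give tert-butyl 3-oxohexanoate F5 through ketene 14. Acylation with 16 (MgCl2, pyridine) should give 1-tert-butyl 5-methyl 2-butanoyl-3-oxopentanedioate F6, which DBU closes to tert-butyl 4-hydroxy-2-oxo-6-propyl-2H-pyran-5-carboxylate F7. Me2SO4 and K2CO3 should give tert-butyl 4-methoxy-2-oxo-6-propyl-2H-pyran-5-carboxylate F8. CF3CO2H in CH2Cl2 should release 4-methoxy-2-oxo-6-propyl-2H-pyran-5-carboxylic acid F9, and oxalyl chloride with catalytic DMF should give 4-methoxy-2-oxo-6-propyl-2H-pyran-5-carbonyl chloride F10. Acylation of phenol 10 (Et3N, DMAP, CH2Cl2) comes back to the route at 19.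

3. Step 4. Deprotonation at the crowded position between an OMOM group and the propyl chain may be slow or incomplete, and the alkyllithium may instead attack silicon and remove the silyl ether. The fallback fixes the site by electrophilic substitution instead of deprotonation. It sets out from 6. NBS in MeCN at 0 °C should brominate the only free ring position, which is ortho to one OMOM group and para to the other, to give [3-bromo-2,6-bis(methoxymethoxy)-4-propylphenoxy](tert-butyl)dimethylsilane F11. Bromine–lithium exchange with n-BuLi in THF at −78 °C comes back to the route at aryllithium 7, which is carboxylated and benzylated to 9 as in step 4.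

Further compounds
F1 | step 10 | 1,3-dimethoxy-5-propylbenzene | CCCc1cc(OC)cc(OC)c1
F2 | step 10 | 2,4-dimethoxy-6-propylbenzaldehyde | CCCc1cc(OC)cc(OC)c1C=O
F3 | step 10 | 2,4-dimethoxy-6-propylbenzoic acid | CCCc1cc(OC)cc(OC)c1C(=O)O
F4 | step 10 | 2,4-dimethoxy-6-propylbenzoyl chloride | CCCc1cc(OC)cc(OC)c1C(Cl)=O
F5 | step 8 | tert-butyl 3-oxohexanoate | CCCC(=O)CC(=O)OC(C)(C)C
F6 | step 8 | 1-tert-butyl 5-methyl 2-butanoyl-3-oxopentanedioate | CCCC(=O)C(C(=O)CC(=O)OC)C(=O)OC(C)(C)C
F7 | step 8 | tert-butyl 4-hydroxy-2-oxo-6-propyl-2H-pyran-5-carboxylate | CCCc1oc(=O)cc(O)c1C(=O)OC(C)(C)C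
F8 | step 8 | tert-butyl 4-methoxy-2-oxo-6-propyl-2H-pyran-5-carboxylate | CCCc1oc(=O)cc(OC)c1C(=O)OC(C)(C)C
F9 | step 8 | 4-methoxy-2-oxo-6-propyl-2H-pyran-5-carboxylic acid | CCCc1oc(=O)cc(OC)c1C(=O)O
F10 | step 8 | 4-methoxy-2-oxo-6-propyl-2H-pyran-5-carbonyl chloride | CCCc1oc(=O)cc(OC)c1C(Cl)=O
F11 | step 4 | [3-bromo-2,6-bis(methoxymethoxy)-4-propylphenoxy](tert-butyl)dimethylsilane | CCCc1cc(OCOC)c(O[Si](C)(C)C(C)(C)C)c(OCOC)c1Br
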